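Single ring comes slowly in the dawn run, 43.4 % of the charge after 2.50 h, from a closure of starting material that the list of suspects gives as running both ways.

| flask | starting material | remark | time |
|---|---|---|---|
| dawn | 12 mM | run made earlier |  |
| summer | 210 mM | run made earlier |  |
| teal | 20 mM |  | 12 h |
| violet | 40 mM |  | 12 h |
| amber | 80 mM |  | 12 h |
| red | 150 mM |  | 12 h |
| grey | 300 mM |  | 12 h |

- dawn (time / h: single ring / %): 0.500: 15.8; 1.00: 26.5; 2.50: 43.4; 6.00: 50.1
- summer (time / h: single ring / %): 0.500: 11.5; 1.00: 14.7; 2.50: 16.3; 6.00: 14.3

(each reading ± 0.3 percentage points)

- in percentages every species weighs as the starting material in it: one open dimer or ring dimer counts as two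
- in percentages every species weighs as the starting material in it: one open trimer counts as three
- on the list of suspects stand: starting material + open dimer -> open trimer; starting material <-> single ring; open dimer -> ring dimer; 2 starting material -> open dimer
- "hardly changes" means that all values lie within two and a half points (for a concentration: within two and a half percent of the largest)

- [single ring] at the end for teal, violet, amber, red, grey, in this order
- the course of these numbers from the first flask to the last (hardly changes / rises, then falls / rises all the way / falls all the way / falls, then rises)

One thing looks contradictory: after 6.00 h the dawn run holds 50.1 % of its charge as single ring and the summer run holds 14.3 %, yet c(single ring) is 6.01 mM in dawn and 30.0 mM in summer.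

I clear this by replacing each early curve by its mean. In dawn's first 0.500 h, setting aside both second-order loss and the return of single ring, the mean share of starting material is one minus half the ring reading, which gives a forward closure constant of 0.343 h⁻¹, a half-life of 2.02 h by the forward step alone. With that constant, summer's first reading of 11.5 % means a mean share of 0.670, so a mean c(starting material) of 141 mM. A straight fall to that mean has lost 66.0 % of the charge, and what the ring reading does not account for I book to second-order steps. Dividing the closure constant by the second-order constant gives the crossover charge c× = 29.7 mM, the charge at which closure and second-order loss run level, an effective molarity. The mean of the square along that line stands 8.09 % above the square of the mean, and c× moves up by as much, which I accept.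

Dawn lies below c× by a factor of 2.48, and summer lies above it by 7.06, and from dawn to summer the share read at 6.00 h falls by a factor of 3.50 while the charge grows by 17.5. The local order of c(single ring) in the charge is then 1/(1 + c/c×), and I commit to a rise that flattens, with order 0.598 at teal and 0.0902 at grey.

The forecast gives 8.8 mM, 13.6 mM, 18.5 mM, 23 mM and 26.5 mM, shape rises all the way, on the ground that “Percent falls with loading, but less than proportionally”.

The flasks give 8.10 mM, 12.0 mM, 16.1 mM, 19.7 mM and 23.3 mM, shape rises all the way, with grey 3.20 mM below the forecast.

    starting material + open dimer → open trimer (k = 25.9 L mol⁻¹ h⁻¹)
    starting material ⇌ single ring (K = 1.59, k = 0.373 h⁻¹)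
    open dimer → ring dimer (k = 0.0965 h⁻¹)
    2 starting material → open dimer (k = 4.15 L mol⁻¹ h⁻¹)

The local order at teal is 0.65 against my 0.598, and from red to grey the row climbs with order 0.242 against my 0.0902 at grey. In teal at 0.705 h, closure, forward step alone, uses starting material 3.2 times as fast as dimerisation, while open dimer goes to open trimer 3.8 times as fast as to ring dimer. After 12.0 h teal holds 40.5 % as single ring and 22.6 % as open trimer.

(The runs come from a simulation on assumed constants.)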